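**Retrosynthetic overview**
- The target is a 2,3-cis-3,4-trans flavan-3-ol (7,8,4'-trihydroxy) joined through C4 to C6 of a 2,3-cis-3,4-trans flavan-3,4-diol; the last operations are global hydrogenolysis and hydroxylation of the lower C4.
- Key disconnection: both C4–C4a bonds are cut at once, back to an acyclic bis-epoxide that already holds the interflavan C–C bond. A double 6-endo epoxy–arene Friedel–Crafts cyclization closes ring C of the upper unit first (C4 set by inversion), then ring C of the lower unit.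
- The bis-epoxide comes from two Mitsunobu inversions that turn erythro epoxy alcohols into threo aryl ethers (threo = 2,3-cis after ring closure).
- Upper arm: chalcone from the central benzaldehyde, Juliá–Colonna epoxidation, Zn(BH4)2 reduction. Lower arm: Sharpless kinetic resolution of an aryl vinyl carbinol.
- Rings A and B of both units are bought (pyrogallol, 2,3,4-trihydroxybenzaldehyde, one benzaldehyde, one acetophenone).

Assumption: flavan numbering is used for both units; "upper" is the 4-linked unit, "lower" the 6-linked unit with the free 4-OH; compounds 1, 2, 4, 5, 8 and 11 are taken as commercial.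

**Route**

Step 1
Reactants: 1 pyrogallol; 2 dichlorodiphenylmethane
Product: 3 2,2-diphenyl-1,3-benzodioxol-4-ol
Conditions: neat, 170 °C, N2 sweep
Reagents that add atoms: none
Why: Diphenylmethylene ketal formation on two adjacent phenols leaves one outer OH free, and symmetry allows only one product.

Step 2
Reactants: 4 3,4-bis(benzyloxy)benzaldehyde; 5 vinylmagnesium bromide
Product: 6 rac-1-[3,4-bis(benzyloxy)phenyl]prop-2-en-1-ol
Conditions: THF, −78 to 0 °C; aq NH4Cl
Reagents that add atoms: none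
Why: Grignard 1,2-addition to an aryl aldehyde gives the racemic allylic alcohol needed for a kinetic resolution.

Step 3
Reactants: 6 rac-1-[3,4-bis(benzyloxy)phenyl]prop-2-en-1-ol
Product: 7 (S)-[3,4-bis(benzyloxy)phenyl][(2R)-oxiran-2-yl]methanol (erythro)
Conditions: Ti(OiPr)4 (0.15 equiv), L-(+)-DIPT (0.18 equiv), TBHP (0.45 equiv), 4 Å MS, CH2Cl2, −20 °C
Reagents that add atoms: tert-butyl hydroperoxide, CC(C)(C)OO
Why: Sharpless kinetic resolution: with L-(+)-tartrate the (R)-carbinol is epoxidized fast and hydroxyl-directed to the erythro epoxy alcohol, which sets the future lower C3 and (before inversion) C2, while (S)-6 stays behind.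

Step 4
Reactants: 7 (S)-[3,4-bis(benzyloxy)phenyl][(2R)-oxiran-2-yl]methanol; 8 2,3,4-trihydroxybenzaldehyde (1.3 equiv)
Product: 9 4-{(R)-[3,4-bis(benzyloxy)phenyl][(2R)-oxiran-2-yl]methoxy}-2,3-dihydroxybenzaldehyde
Conditions: PPh3, DIAD, THF, 0 °C to rt
Reagents that add atoms: none
Why: Mitsunobu etherification: only the 4-OH (para to CHO, pKa about 7; the 2-OH is hydrogen-bonded, the 3-OH is an ordinary phenol) is alkylated, and SN2 inversion at the benzylic carbinol gives the threo aryl ether that encodes lower 2,3-cis.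

Step 5
Reactants: 9 4-{(R)-[3,4-bis(benzyloxy)phenyl][(2R)-oxiran-2-yl]methoxy}-2,3-dihydroxybenzaldehyde
Product: 10 2,3-bis(benzyloxy)-4-{(R)-[3,4-bis(benzyloxy)phenyl][(2R)-oxiran-2-yl]methoxy}benzaldehyde
Conditions: BnBr (3 equiv), K2CO3, Bu4NI (cat.), DMF, 0 °C then 45 °C
Reagents that add atoms: benzyl bromide, BrCc1ccccc1
Why: Williamson benzylation of the two remaining phenols; with excess BnBr, O-benzylation of the 3-phenoxide outruns its 6-exo attack on the neighbouring epoxide, and no stereocentre is touched.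

Step 6
Reactants: 10 2,3-bis(benzyloxy)-4-{(R)-[3,4-bis(benzyloxy)phenyl][(2R)-oxiran-2-yl]methoxy}benzaldehyde; 11 1-[4-(benzyloxy)phenyl]ethanone
Product: 12 (E)-3-[2,3-bis(benzyloxy)-4-{(R)-[3,4-bis(benzyloxy)phenyl][(2R)-oxiran-2-yl]methoxy}phenyl]-1-[4-(benzyloxy)phenyl]prop-2-en-1-one
Conditions: Ba(OH)2·8H2O (0.5 equiv), MeOH/THF 1:1, 40 °C
Reagents that add atoms: none
Why: Claisen–Schmidt condensation (aldol, then E1cB dehydration) gives the E-enone, and the mild barium base spares the epoxide and the benzylic aryl ether.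

Step 7
Reactants: 12 the E-chalcone
Product: 13 {(2R,3S)-3-[2,3-bis(benzyloxy)-4-{(R)-[3,4-bis(benzyloxy)phenyl][(2R)-oxiran-2-yl]methoxy}phenyl]oxiran-2-yl}[4-(benzyloxy)phenyl]methanone
Conditions: poly-L-leucine (cat.), urea·H2O2, DBU, THF, rt
Reagents that add atoms: hydrogen peroxide (from its urea adduct), OO
Why: Juliá–Colonna asymmetric nucleophilic (Weitz–Scheffer) epoxidation: the poly-L-leucine helix delivers hydroperoxide to one enone face and gives the trans-(2R,3S)-epoxy ketone, i.e. the upper C3 and (before inversion) C4.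

Step 8
Reactants: 13 the (2R,3S)-epoxy ketone
Product: 14 (S)-[4-(benzyloxy)phenyl]{(2S,3S)-3-[2,3-bis(benzyloxy)-4-{(R)-[3,4-bis(benzyloxy)phenyl][(2R)-oxiran-2-yl]methoxy}phenyl]oxiran-2-yl}methanol (erythro)
Conditions: Zn(BH4)2, Et2O/THF, −20 °C
Reagents that add atoms: none
Why: Chelation-controlled reduction: zinc bridges the carbonyl and epoxide oxygens and hydride adds from the open face to give the erythro epoxy alcohol, while both epoxides survive at this temperature.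

Step 9
Reactants: 14 the erythro epoxy alcohol; 3 2,2-diphenyl-1,3-benzodioxol-4-ol
Product: 15 4-{(R)-[4-(benzyloxy)phenyl]{(2R,3S)-3-[2,3-bis(benzyloxy)-4-{(R)-[3,4-bis(benzyloxy)phenyl][(2R)-oxiran-2-yl]methoxy}phenyl]oxiran-2-yl}methoxy}-2,2-diphenyl-1,3-benzodioxole
Conditions: PPh3, DIAD, toluene/THF, 0 °C to rt
Reagents that add atoms: none
Why: Mitsunobu etherification with SN2 inversion at the benzylic carbinol (the adjacent epoxide disfavours ionization) gives the threo aryl ether, fixing upper C2 cis to the C3 oxygen.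

Step 10
Reactants: 15 the bis-epoxide
Product: 17 (2R,3R,4R)-2-[4-(benzyloxy)phenyl]-4-{(2R,3R)-7,8-bis(benzyloxy)-2-[3,4-bis(benzyloxy)phenyl]-3-hydroxychroman-6-yl}-7,8-(diphenylmethylenedioxy)chroman-3-ol, via upper-ring-closed monoepoxide 16 (not isolated)
Conditions: HFIP/CH2Cl2 4:1 (5 mM), 0 °C, 1 h; then BF3·OEt2 (20 mol %), 0 °C to rt
Reagents that add atoms: none
Why: Proposed new method: a one-pot double 6-endo epoxy–arene Friedel–Crafts cyclization; HFIP first activates the very electron-rich benzylic epoxide so that C5 of the benzodioxole (ortho to the ether oxygen, para to a ketal oxygen) attacks the benzylic carbon with inversion (trans-epoxide gives 3,4-trans, upper C4 set), then the Lewis acid lets the central ring (ortho to its ether oxygen, para to OBn) open the terminal epoxide at CH2 (the internal carbon is deactivated by the β-aryloxy group, and 5-endo attack by ring B is geometrically disfavoured); the closest known reactions are the stereospecific HFIP-promoted 6-endo cyclizations of aryl ethers of 3-arylglycidols to trans-4-arylchroman-3-ols and of aryl glycidyl ethers to chroman-3-ols.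

Step 11
Reactants: 17 the protected bis-flavan
Product: 18 (2R,3R,4S)-7,8-bis(benzyloxy)-2-[3,4-bis(benzyloxy)phenyl]-6-{(2R,3R,4R)-2-[4-(benzyloxy)phenyl]-3-hydroxy-7,8-(diphenylmethylenedioxy)chroman-4-yl}chroman-3,4-diol
Conditions: DDQ (1.3 equiv), CH2Cl2/H2O 10:1, 0 °C to rt
Reagents that add atoms: water, O
Why: DDQ benzylic hydride abstraction at the lower C4 (its axial C–H is aligned with the 7-alkoxy-activated ring A, whereas the upper C4–H is quasi-equatorial, tertiary and shielded by two aryl rings) gives a C4 cation that water captures anti to the axial 3-OH, giving the 3,4-trans alcohol.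

Step 12
Reactants: 18 the protected flavan-3,4-diol dimer
Product: 19 (2R,3R,4S)-2-(3,4-dihydroxyphenyl)-6-[(2R,3R,4S)-3,7,8-trihydroxy-2-(4-hydroxyphenyl)chroman-4-yl]chroman-3,4,7,8-tetrol (target)
Conditions: H2 (1 atm), Pd(OH)2/C, THF/H2O 9:1, rt, 3 h
Reagents that add atoms: none
Why: Hydrogenolysis of five O-benzyl ethers and the diphenylmethylene ketal under neutral, alcohol-free conditions is faster than cleavage of the benzylic C4–OH and C2–O1 bonds, so no stereocentre changes.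

**Compound list**

1 | pyrogallol | Oc1cccc(O)c1O | starting material
2 | dichlorodiphenylmethane | ClC(Cl)(c1ccccc1)c1ccccc1 | starting material
3 | 2,2-diphenyl-1,3-benzodioxol-4-ol | Oc1cccc2OC(c3ccccc3)(c3ccccc3)Oc12 | intermediate
4 | 3,4-bis(benzyloxy)benzaldehyde | O=Cc1ccc(OCc2ccccc2)c(OCc2ccccc2)c1 | starting material
5 | vinylmagnesium bromide | C=C[Mg]Br | starting material
6 | rac-1-[3,4-bis(benzyloxy)phenyl]prop-2-en-1-ol | C=CC(O)c1ccc(OCc2ccccc2)c(OCc2ccccc2)c1 | intermediate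
7 | (S)-[3,4-bis(benzyloxy)phenyl][(2R)-oxiran-2-yl]methanol (erythro) | O[C@@H](c1ccc(OCc2ccccc2)c(OCc2ccccc2)c1)[C@H]1CO1 | intermediate
8 | 2,3,4-trihydroxybenzaldehyde | O=Cc1ccc(O)c(O)c1O | starting material
9 | 4-{(R)-[3,4-bis(benzyloxy)phenyl][(2R)-oxiran-2-yl]methoxy}-2,3-dihydroxybenzaldehyde | O=Cc1ccc(O[C@H](c2ccc(OCc3ccccc3)c(OCc3ccccc3)c2)[C@H]2CO2)c(O)c1O | intermediate
10 | 2,3-bis(benzyloxy)-4-{(R)-[3,4-bis(benzyloxy)phenyl][(2R)-oxiran-2-yl]methoxy}benzaldehyde | O=Cc1ccc(O[C@H](c2ccc(OCc3ccccc3)c(OCc3ccccc3)c2)[C@H]2CO2)c(OCc2ccccc2)c1OCc1ccccc1 | intermediate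
11 | 1-[4-(benzyloxy)phenyl]ethanone | CC(=O)c1ccc(OCc2ccccc2)cc1 | starting material
12 | (E)-chalcone of 10 and 11 (named in step 6) | O=C(/C=C/c1ccc(O[C@H](c2ccc(OCc3ccccc3)c(OCc3ccccc3)c2)[C@H]2CO2)c(OCc2ccccc2)c1OCc1ccccc1)c1ccc(OCc2ccccc2)cc1 | intermediate
13 | trans-(2R,3S)-epoxy ketone (named in step 7) | O=C([C@@H]1O[C@H]1c1ccc(O[C@H](c2ccc(OCc3ccccc3)c(OCc3ccccc3)c2)[C@H]2CO2)c(OCc2ccccc2)c1OCc1ccccc1)c1ccc(OCc2ccccc2)cc1 | intermediate
14 | erythro epoxy alcohol, carbinol S, oxirane (2S,3S) (named in step 8) | O[C@H]([C@@H]1O[C@H]1c1ccc(O[C@H](c2ccc(OCc3ccccc3)c(OCc3ccccc3)c2)[C@H]2CO2)c(OCc2ccccc2)c1OCc1ccccc1)c1ccc(OCc2ccccc2)cc1 | intermediate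
15 | threo bis-epoxide aryl ether, ether carbon R, oxirane (2R,3S) (named in step 9) | O(c1cccc2OC(c3ccccc3)(c3ccccc3)Oc12)[C@@H]([C@@H]1O[C@H]1c1ccc(O[C@H](c2ccc(OCc3ccccc3)c(OCc3ccccc3)c2)[C@H]2CO2)c(OCc2ccccc2)c1OCc1ccccc1)c1ccc(OCc2ccccc2)cc1 | intermediate
16 | (2R,3R,4S)-2-[4-(benzyloxy)phenyl]-4-[2,3-bis(benzyloxy)-4-{(R)-[3,4-bis(benzyloxy)phenyl][(2R)-oxiran-2-yl]methoxy}phenyl]-7,8-(diphenylmethylenedioxy)chroman-3-ol (2,3-cis-3,4-trans) | C(c1ccccc1)Oc1ccc([C@H]2Oc3c(ccc4OC(c5ccccc5)(c5ccccc5)Oc34)[C@H](c3ccc(c(OCc5ccccc5)c3OCc3ccccc3)O[C@H](c3ccc(OCc5ccccc5)c(OCc5ccccc5)c3)[C@H]3CO3)[C@H]2O)cc1 | intermediate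
17 | protected bis-flavan, upper (2R,3R,4R), lower (2R,3R), all 2,3-cis, upper 3,4-trans (named in step 10; the upper C4 descriptor differs from 16 and 19 only through CIP priorities) | C(c1ccccc1)Oc1ccc([C@H]2Oc3c(ccc4OC(c5ccccc5)(c5ccccc5)Oc34)[C@H](c3cc4c(c(OCc5ccccc5)c3OCc3ccccc3)O[C@H](c3ccc(OCc5ccccc5)c(OCc5ccccc5)c3)[C@H](O)C4)[C@H]2O)cc1 | intermediate
18 | protected target with lower 4β-OH, upper (2R,3R,4R), lower (2R,3R,4S) (named in step 11) | C(c1ccccc1)Oc1ccc([C@H]2Oc3c(ccc4OC(c5ccccc5)(c5ccccc5)Oc34)[C@H](c3cc4c(c(OCc5ccccc5)c3OCc3ccccc3)O[C@H](c3ccc(OCc5ccccc5)c(OCc5ccccc5)c3)[C@H](O)[C@H]4O)[C@H]2O)cc1 | intermediate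
19 | (2R,3R,4S)-2-(3,4-dihydroxyphenyl)-6-[(2R,3R,4S)-3,7,8-trihydroxy-2-(4-hydroxyphenyl)chroman-4-yl]chroman-3,4,7,8-tetrol | Oc1ccc([C@H]2Oc3c(ccc(O)c3O)[C@H](c3cc4c(c(O)c3O)O[C@H](c3ccc(O)c(O)c3)[C@H](O)[C@H]4O)[C@H]2O)cc1 | target

**Count**
Total steps: 12. Longest linear sequence: 11 (steps 2 to 12, from 4).

**Steps most likely to fail, with fallbacks**

Step 10 (double cyclization; the terminal epoxide may not close under acid, or the benzylic ethers may ionize). The fallback replaces the cationic closure of the lower ring by an aryllithium closure. It sets out from 8, which is brominated (Br2, AcOH) to 5-bromo-2,3,4-trihydroxybenzaldehyde F1. The conditions of steps 4 to 9 then give in turn bromo ether F2, bromo dibenzyl ether F3, bromo chalcone F4, bromo epoxy ketone F5, bromo epoxy alcohol F6 and bromo bis-epoxide F7. HFIP alone closes the upper ring to bromo monoepoxide F8. MeLi (1 equiv, for the free OH), then t-BuLi (2.2 equiv) and BF3·OEt2 in THF at −78 °C make the aryllithium, which opens the terminal epoxide at CH2 (6-endo), and the route comes back at 17.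

Step 11 (DDQ may attack the doubly benzylic upper C4–H or over-oxidize to the ketone). The fallback brings the C4 oxygen in as a carbonyl instead of by C–H oxidation. It sets out from 16, isolated by stopping step 10 before BF3·OEt2 is added. KOH in DMSO/H2O at 60 °C opens the terminal epoxide at CH2 to triol F9. TEMPO (cat.) with PhI(OAc)2 in CH2Cl2 oxidizes only the primary alcohol to α-hydroxy aldehyde F10. In dilute HFIP at rt the central ring adds to the aldehyde (intramolecular Friedel–Crafts hydroxyalkylation), and the C4 epimers equilibrate through the benzylic cation to the 3,4-trans alcohol, coming back at 18.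

Step 7 (Juliá–Colonna epoxidation is slow and less selective on electron-rich, ortho-substituted chalcones). The fallback reduces first and then uses a hydroxyl-directed electrophilic epoxidation. It sets out from 12: NaBH4 with CeCl3·7H2O in MeOH/THF at −40 °C gives allylic alcohol F11 as both carbinol epimers. Ti(OiPr)4, L-(+)-DIPT and TBHP (0.5 equiv) with 4 Å MS in CH2Cl2 at −20 °C epoxidize only the (R)-carbinol epimer, to the erythro epoxy alcohol, coming back at 14.

**Further compounds**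

F1 | step 10 | 5-bromo-2,3,4-trihydroxybenzaldehyde | O=Cc1cc(Br)c(O)c(O)c1O
F2 | step 10 | 5-bromo analogue of 9 (Br ortho to the ether oxygen) | O=Cc1cc(Br)c(O[C@H](c2ccc(OCc3ccccc3)c(OCc3ccccc3)c2)[C@H]2CO2)c(O)c1O
F3 | step 10 | 5-bromo analogue of 10 | O=Cc1cc(Br)c(O[C@H](c2ccc(OCc3ccccc3)c(OCc3ccccc3)c2)[C@H]2CO2)c(OCc2ccccc2)c1OCc1ccccc1
F4 | step 10 | bromo analogue of chalcone 12 | O=C(/C=C/c1cc(Br)c(O[C@H](c2ccc(OCc3ccccc3)c(OCc3ccccc3)c2)[C@H]2CO2)c(OCc2ccccc2)c1OCc1ccccc1)c1ccc(OCc2ccccc2)cc1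
F5 | step 10 | bromo analogue of epoxy ketone 13 | O=C([C@@H]1O[C@H]1c1cc(Br)c(O[C@H](c2ccc(OCc3ccccc3)c(OCc3ccccc3)c2)[C@H]2CO2)c(OCc2ccccc2)c1OCc1ccccc1)c1ccc(OCc2ccccc2)cc1
F6 | step 10 | bromo analogue of epoxy alcohol 14 | O[C@H]([C@@H]1O[C@H]1c1cc(Br)c(O[C@H](c2ccc(OCc3ccccc3)c(OCc3ccccc3)c2)[C@H]2CO2)c(OCc2ccccc2)c1OCc1ccccc1)c1ccc(OCc2ccccc2)cc1
F7 | step 10 | bromo analogue of bis-epoxide 15 | O(c1cccc2OC(c3ccccc3)(c3ccccc3)Oc12)[C@@H]([C@@H]1O[C@H]1c1cc(Br)c(O[C@H](c2ccc(OCc3ccccc3)c(OCc3ccccc3)c2)[C@H]2CO2)c(OCc2ccccc2)c1OCc1ccccc1)c1ccc(OCc2ccccc2)cc1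
F8 | step 10 | bromo analogue of 16 (upper ring closed, Br at the future lower C4a) | C(c1ccccc1)Oc1ccc([C@H]2Oc3c(ccc4OC(c5ccccc5)(c5ccccc5)Oc34)[C@H](c3cc(Br)c(c(OCc5ccccc5)c3OCc3ccccc3)O[C@H](c3ccc(OCc5ccccc5)c(OCc5ccccc5)c3)[C@H]3CO3)[C@H]2O)cc1
F9 | step 11 | triol from 16 (terminal epoxide opened to the 1,2-diol) | C(c1ccccc1)Oc1ccc([C@H]2Oc3c(ccc4OC(c5ccccc5)(c5ccccc5)Oc34)[C@H](c3ccc(c(OCc5ccccc5)c3OCc3ccccc3)O[C@H](c3ccc(OCc5ccccc5)c(OCc5ccccc5)c3)[C@H](O)CO)[C@H]2O)cc1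
F10 | step 11 | α-hydroxy aldehyde from F9 | C(c1ccccc1)Oc1ccc([C@H]2Oc3c(ccc4OC(c5ccccc5)(c5ccccc5)Oc34)[C@H](c3ccc(c(OCc5ccccc5)c3OCc3ccccc3)O[C@H](c3ccc(OCc5ccccc5)c(OCc5ccccc5)c3)[C@H](O)C=O)[C@H]2O)cc1
F11 | step 7 | allylic alcohol from 12 (both carbinol epimers, E-alkene) | OC(/C=C/c1ccc(O[C@H](c2ccc(OCc3ccccc3)c(OCc3ccccc3)c2)[C@H]2CO2)c(OCc2ccccc2)c1OCc1ccccc1)c1ccc(OCc2ccccc2)cc1
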